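The 3(2H)-furanone (C10, O, C3, C2, C1; germacrane numbering, see remark 1) is treated as a cycloisomerised α′-hydroxy ynone, so the route rests on cutting its O–C3 bond across the ten-membered carbocycle. A monovalent gold catalyst closes this ring last: the tertiary C10 hydroxyl adds transannularly (5-endo-dig) to C3 of a strained C1-keto C2≡C3 cyclodecenyne, forming the oxygen bridge and the C2=C3 enol ether in one strain-releasing operation. The precursor is a macrocyclic hydroxy ynone that already carries the trans-fused methylene lactone and the C8 methacrylate; it comes from a Sonogashira union (C3–C4) and a CrCl2 Barbier macrocyclisation (C7–C8) of a bromomethyl butenolide onto an aldehyde.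

Key step: step 18

Remark 1: atom labels are the germacrane positions of the target (C1 ketone, C2=C3 enol-ether olefin, C4=C5 olefin, C6 lactone carbinol, C7, C8 ester carbinol, C9 methylene, C10 quaternary carbon, C11=C13 exocyclic methylene, C12 lactone carbonyl, C14 methyl, C15 hydroxymethyl); in these labels the target is 6R,7R,8R,10S with C3 and C6 cis across C4=C5.
Remark 2: the CIP descriptor at C6 and the E/Z descriptor of C4=C5 change along the route only because substituent priorities change; the geometry is the same throughout.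
Remark 3: the C1 carbinol made in step 9 is carried as an epimer mixture (left undefined in the SMILES) because step 17 turns it into the C1 ketone.
Remark 4 (assumption): the lipase in step 2 is taken to follow the Kazlauskas rule; were its preference reversed, the acetate would be methanolysed and carried on instead.

Step 1
Reactants: 1 tert-butyl(diphenyl)(prop-2-yn-1-yloxy)silane; 2 acrolein
Product: 4 rac-6-[(tert-butyldiphenylsilyl)oxy]hex-1-en-4-yn-3-ol, via lithium acetylide 3 (not isolated)
Conditions: n-BuLi, THF, −78 °C; then 2, −78 °C; H2O quench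
Reagents that add atoms: none
Why: Deprotonation of the terminal alkyne and 1,2-addition of the lithium acetylide to the enal (acetylide addition to an aldehyde) should give the racemic vinyl alkynyl carbinol, whose carbinol carbon becomes C6 and is resolved in step 2.

Step 2
Reactants: 4 rac-6-[(tert-butyldiphenylsilyl)oxy]hex-1-en-4-yn-3-ol
Product: 5 (3S)-6-[(tert-butyldiphenylsilyl)oxy]hex-1-en-4-yn-3-ol
Conditions: Pseudomonas fluorescens lipase, vinyl acetate, hexane, rt, stopped near half conversion; chromatography
Reagents that add atoms: none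
Why: Lipase-catalysed kinetic resolution by transesterification, in which the enzyme should acetylate the (R)-alcohol (Kazlauskas rule, vinyl as medium and silyloxypropynyl as large group) and leave (S)-5, which fixes C6.

Step 3
Reactants: 5 (3S)-6-[(tert-butyldiphenylsilyl)oxy]hex-1-en-4-yn-3-ol
Product: 7 (3S,4Z)-6-[(tert-butyldiphenylsilyl)oxy]-5-iodohexa-1,4-dien-3-ol, via alkenylaluminate 6 (not isolated)
Conditions: NaAlH2(OCH2CH2OCH3)2, THF, 0 °C to rt; then I2, THF, −78 °C
Reagents that add atoms: iodine, [I][I]
Why: Hydroxyl-directed trans-hydroalumination of the propargylic alcohol delivers hydride to C5 and aluminium to C4, and iodinolysis with retention should give the vinyl iodide with iodine cis to C6 (hydroalumination–iodination of a propargylic alcohol).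

Step 4
Reactants: 7 (3S,4Z)-6-[(tert-butyldiphenylsilyl)oxy]-5-iodohexa-1,4-dien-3-ol
Product: 8 (3S,4Z)-6-[(tert-butyldiphenylsilyl)oxy]-5-iodohexa-1,4-dien-3-yl prop-2-enoate
Conditions: acryloyl chloride, i-Pr2NEt, CH2Cl2, −78 to 0 °C
Reagents that add atoms: acryloyl chloride, C=CC(=O)Cl
Why: O-acylation of the secondary alcohol at low temperature installs C11 and C12 without touching the C6 stereocentre.

Step 5
Reactants: 8 (3S,4Z)-6-[(tert-butyldiphenylsilyl)oxy]-5-iodohexa-1,4-dien-3-yl prop-2-enoate
Product: 9 (3S,4Z)-6-[(tert-butyldiphenylsilyl)oxy]-5-iodohexa-1,4-dien-3-yl 2-(hydroxymethyl)prop-2-enoate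
Conditions: aqueous HCHO, DABCO, 1,4-dioxane/H2O, rt
Reagents that add atoms: formaldehyde, C=O
Why: Morita–Baylis–Hillman α-hydroxymethylation of the acrylate (DABCO adds, the ammonium enolate traps formaldehyde, DABCO leaves) installs C13 as a free allylic alcohol that is inert to palladium in step 12.

Step 6
Reactants: 9 (3S,4Z)-6-[(tert-butyldiphenylsilyl)oxy]-5-iodohexa-1,4-dien-3-yl 2-(hydroxymethyl)prop-2-enoate
Product: 10 (5S)-5-[(1Z)-3-[(tert-butyldiphenylsilyl)oxy]-2-iodoprop-1-en-1-yl]-3-(hydroxymethyl)furan-2(5H)-one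
Conditions: second-generation Grubbs catalyst (5 mol%), CH2Cl2 (5 mM), 40 °C
Reagents that add atoms: none
Why: Ring-closing metathesis between the vinyl group and the 1,1-disubstituted acrylate olefin should close the butenolide (C7=C11) with loss of ethylene, the hindered trisubstituted iodoalkene staying out of the reaction and C6 untouched.

Step 7
Reactants: 11 (R)-2-methylglycidol
Product: 12 (2S)-2-methylpent-4-ene-1,2-diol
Conditions: CH2=CHMgBr (3.5 equiv), CuI (10 mol%), THF, −40 to 0 °C
Reagents that add atoms: vinylmagnesium bromide, C=C[Mg]Br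
Why: Copper-catalysed Grignard opening of the epoxide at its unsubstituted carbon (SN2) leaves the quaternary carbon, the future C10, untouched, so its configuration is carried over from 11.

Step 8
Reactants: 12 (2S)-2-methylpent-4-ene-1,2-diol
Product: 13 (2S)-2-hydroxy-2-methylpent-4-enal
Conditions: SO3·pyridine, DMSO, i-Pr2NEt, CH2Cl2, 0 °C; used crude (volatile)
Reagents that add atoms: none
Why: Parikh–Doering oxidation can only oxidise the primary alcohol, and the α-carbon has no hydrogen, so C10 cannot epimerise.

Step 9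
Reactants: 13 (2S)-2-hydroxy-2-methylpent-4-enal
Product: 14 (4S)-4-methylhept-6-en-1-yne-3,4-diol (epimers at the new carbinol C1)
Conditions: HC≡CMgBr (3 equiv), THF, −78 to 0 °C
Reagents that add atoms: ethynylmagnesium bromide, C#C[Mg]Br
Why: Grignard 1,2-addition to the aldehyde brings in C2 and C3, and the low facial selectivity at C1 is irrelevant because C1 later becomes a ketone.

Step 10
Reactants: 14 (4S)-4-methylhept-6-en-1-yne-3,4-diol
Product: 15 (4S)-5-ethynyl-2,2,4-trimethyl-4-(prop-2-en-1-yl)-1,3-dioxolane
Conditions: 2,2-dimethoxypropane, PPTS (cat.), CH2Cl2, rt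
Reagents that add atoms: 2,2-dimethoxypropane, COC(C)(C)OC
Why: Acid-catalysed transketalisation ties the C1/C10 diol into a temporary dioxolane that masks both hydroxyls until step 16.

Step 11
Reactants: 15 (4S)-5-ethynyl-2,2,4-trimethyl-4-(prop-2-en-1-yl)-1,3-dioxolane
Product: 17 2-[(4S)-5-ethynyl-2,2,4-trimethyl-1,3-dioxolan-4-yl]acetaldehyde, via diol 16 (not isolated)
Conditions: OsO4 (2 mol%), NaIO4, 2,6-lutidine, 1,4-dioxane/H2O, rt
Reagents that add atoms: osmium tetroxide, O=[Os](=O)(=O)=O (oxygen donor for the new C=O, regenerated by sodium periodate, [Na+].[O-]I(=O)(=O)=O)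
Why: Lemieux–Johnson cleavage, in which OsO4 dihydroxylates the terminal alkene much faster than the terminal alkyne and periodate cleaves diol 16 to the C8 aldehyde.

Step 12
Reactants: 10 (5S)-5-[(1Z)-3-[(tert-butyldiphenylsilyl)oxy]-2-iodoprop-1-en-1-yl]-3-(hydroxymethyl)furan-2(5H)-one; 17 2-[(4S)-5-ethynyl-2,2,4-trimethyl-1,3-dioxolan-4-yl]acetaldehyde
Product: 18 2-[(4S)-5-{(3E)-3-{[(tert-butyldiphenylsilyl)oxy]methyl}-4-[(2R)-4-(hydroxymethyl)-5-oxo-2,5-dihydrofuran-2-yl]but-3-en-1-yn-1-yl}-2,2,4-trimethyl-1,3-dioxolan-4-yl]acetaldehyde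
Conditions: Pd(PPh3)4 (5 mol%), CuI (10 mol%), i-Pr2NEt, degassed THF, rt
Reagents that add atoms: none
Why: Sonogashira coupling (oxidative addition of zerovalent palladium into C4–I, transmetalation of the copper acetylide, reductive elimination) forms C3–C4 with retention of olefin geometry, a hindered amine at room temperature being chosen to spare the butenolide γ-centre C6 and the β-alkoxy aldehyde.

Step 13
Reactants: 18 enyne aldehyde (hydroxymethyl butenolide)
Product: 20 2-[(4S)-5-{(3E)-4-[(2R)-4-(bromomethyl)-5-oxo-2,5-dihydrofuran-2-yl]-3-{[(tert-butyldiphenylsilyl)oxy]methyl}but-3-en-1-yn-1-yl}-2,2,4-trimethyl-1,3-dioxolan-4-yl]acetaldehyde, via mesylate 19 (not isolated)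
Conditions: MsCl, Et3N, CH2Cl2, −40 °C; then LiBr, THF, 0 °C
Reagents that add atoms: lithium bromide, [Li+].[Br-]
Why: Mesylation of the only hydroxyl and SN2 displacement by bromide give the allylic bromide after the palladium step, conditions that the aldehyde, acetonide and silyl ether tolerate.

Step 14
Reactants: 20 bromomethyl butenolide aldehyde
Product: 22 macrocyclic alcohol (6R,7R,8S,10S): ten-membered C1–C10 ring with C2≡C3, trans-fused α-methylene-γ-lactone at C6–C7, C8 hydroxyl, C1/C10 acetonide, C15 silyl ether, via allylchromium dichloride 21 (not isolated)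
Conditions: CrCl2 (8 equiv), THF, rt, slow addition of 20 (final 2 mM); aqueous work-up
Reagents that add atoms: none
Why: Nozaki–Hiyama-type Barbier allylation, in which the γ-carbon C7 of allylchromium 21 adds to the C8 aldehyde through a chair transition state; the cis-enyne tether should place C5 and C8 on opposite faces of the butenolide (trans lactone, 7R) and the chain-equatorial chair should set O8 anti to C6 (8S), while high dilution favours ring closure.

Step 15
Reactants: 22 macrocyclic alcohol (8S)
Product: 23 macrocyclic methacrylate (6R,7R,8R,10S), acetonide and silyl ether retained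
Conditions: methacrylic acid, PPh3, DIAD, toluene, 0 °C to rt
Reagents that add atoms: methacrylic acid, C=C(C)C(=O)O
Why: Mitsunobu esterification displaces the C8 oxyphosphonium by methacrylate in an SN2 step, so the ester is installed with inversion from 8S to the required 8R.

Step 16
Reactants: 23 macrocyclic methacrylate acetonide
Product: 24 macrocyclic C1,C10-diol (6R,7R,8R,10S; C1 epimers)
Conditions: CF3CO2H/H2O/THF, 0 °C to rt
Reagents that add atoms: none
Why: Acid hydrolysis removes the temporary dioxolane ring, while the TBDPS ether, the lactone and the methacrylate are stable to brief aqueous acid.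

Step 17
Reactants: 24 macrocyclic diol
Product: 25 macrocyclic α′-hydroxy ynone (6R,7R,8R,10S): C1 ketone, C2≡C3, free C10 hydroxyl
Conditions: Dess–Martin periodinane, CH2Cl2, 0 °C to rt
Reagents that add atoms: none
Why: Dess–Martin oxidation converts the secondary propargylic C1 alcohol (both epimers) into the ynone, and the tertiary C10 hydroxyl cannot be oxidised.

Step 18
Reactants: 25 macrocyclic α′-hydroxy ynone
Product: 26 15-O-tert-butyldiphenylsilyl ether of the target (6R,7R,8R,10S; C4=C5 Z)
Conditions: Ph3PAuNTf2 (5 mol%), CH2Cl2, rt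
Reagents that add atoms: none
Why: The cationic monovalent gold centre π-activates the C2≡C3 triple bond of the ynone, the C10 hydroxyl oxygen adds anti to gold at C3 (the β-carbon of the ynone), and protodeauration of the C2 vinylgold releases the C2=C3 enol ether and the catalyst. The closest known reaction type is the gold-catalysed cycloisomerisation of γ-hydroxy alkynones to 3(2H)-furanones. The furanone ring closes in the 5-endo-dig mode, here transannularly across the ten-membered carbocycle, so that the new O–C3 bond turns the cyclodecenynone into the 11-oxabicyclo[6.2.1]undecane core with C3 and C10 as bridgeheads. No stereocentre is created: C10 (from 11), C6 (step 2), C7 (step 14) and C8 (step 15) are in place and the C4=C5 geometry is not touched. The step needs attack at C3 and not at C2 and must leave the methylene lactone, the methacrylate and the silyl ether alone; the ynone polarisation makes C3 the electrophilic carbon, the 1,2-relationship of the hydroxyl to the C1 carbonyl allows only the five-membered ring, and the electron-poor olefins are not activated by gold. Release of the bending strain of the ten-membered cycloalkyne should add driving force.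

Step 19
Reactants: 26 silyl ether of the target
Product: 27 target, (6R,7R,8R,10S)-8-O-methacryloyl-15-hydroxy furanone-bridged germacranolide
Conditions: HF·pyridine, pyridine, THF, 0 °C to rt
Reagents that add atoms: none
Why: Buffered fluoride cleaves the Si–O bond of the primary allylic silyl ether without adding to the methylene lactone, the dienone or the methacrylate.

Compound list
1 | tert-butyl(diphenyl)(prop-2-yn-1-yloxy)silane | C#CCO[Si](c1ccccc1)(c1ccccc1)C(C)(C)C | starting material
2 | acrolein | C=CC=O | starting material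
3 | lithium acetylide of 1 | [Li]C#CCO[Si](c1ccccc1)(c1ccccc1)C(C)(C)C | intermediate
4 | rac-6-[(tert-butyldiphenylsilyl)oxy]hex-1-en-4-yn-3-ol | C=CC(O)C#CCO[Si](c1ccccc1)(c1ccccc1)C(C)(C)C | intermediate
5 | (3S)-6-[(tert-butyldiphenylsilyl)oxy]hex-1-en-4-yn-3-ol | C=C[C@H](O)C#CCO[Si](c1ccccc1)(c1ccccc1)C(C)(C)C | intermediate
6 | sodium cyclic alkenyl(alkoxy)bis(2-methoxyethoxy)aluminate of 5 (Al on C4, O–Al chelate) | [Na+].COCCO[Al-]1(OCCOC)O[C@@H](C=C)C=C1CO[Si](c2ccccc2)(c2ccccc2)C(C)(C)C | intermediate
7 | (3S,4Z)-6-[(tert-butyldiphenylsilyl)oxy]-5-iodohexa-1,4-dien-3-ol | C=C[C@H](O)/C=C(\I)CO[Si](c1ccccc1)(c1ccccc1)C(C)(C)C | intermediate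
8 | (3S,4Z)-6-[(tert-butyldiphenylsilyl)oxy]-5-iodohexa-1,4-dien-3-yl prop-2-enoate | C=CC(=O)O[C@@H](C=C)/C=C(\I)CO[Si](c1ccccc1)(c1ccccc1)C(C)(C)C | intermediate
9 | (3S,4Z)-6-[(tert-butyldiphenylsilyl)oxy]-5-iodohexa-1,4-dien-3-yl 2-(hydroxymethyl)prop-2-enoate | C=C(CO)C(=O)O[C@@H](C=C)/C=C(\I)CO[Si](c1ccccc1)(c1ccccc1)C(C)(C)C | intermediate
10 | (5S)-5-[(1Z)-3-[(tert-butyldiphenylsilyl)oxy]-2-iodoprop-1-en-1-yl]-3-(hydroxymethyl)furan-2(5H)-one | I/C(CO[Si](c1ccccc1)(c1ccccc1)C(C)(C)C)=C\[C@H]2OC(=O)C(CO)=C2 | intermediate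
11 | (R)-2-methylglycidol | OC[C@]1(C)CO1 | starting material
12 | (2S)-2-methylpent-4-ene-1,2-diol | C=CC[C@](C)(O)CO | intermediate
13 | (2S)-2-hydroxy-2-methylpent-4-enal | C=CC[C@](C)(O)C=O | intermediate
14 | (4S)-4-methylhept-6-en-1-yne-3,4-diol (C3 epimers) | C=CC[C@](C)(O)C(O)C#C | intermediate
15 | (4S)-5-ethynyl-2,2,4-trimethyl-4-(prop-2-en-1-yl)-1,3-dioxolane (C5 epimers) | C=CC[C@]1(C)OC(C)(C)OC1C#C | intermediate
16 | 3-[(4S)-5-ethynyl-2,2,4-trimethyl-1,3-dioxolan-4-yl]propane-1,2-diol | OCC(O)C[C@]1(C)OC(C)(C)OC1C#C | intermediate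
17 | 2-[(4S)-5-ethynyl-2,2,4-trimethyl-1,3-dioxolan-4-yl]acetaldehyde | O=CC[C@]1(C)OC(C)(C)OC1C#C | intermediate
18 | enyne aldehyde with (2R)-4-(hydroxymethyl)butenolide (C3 and C6 cis across C4=C5) | O=CC[C@]1(C)OC(C)(C)OC1C#C/C(CO[Si](c2ccccc2)(c2ccccc2)C(C)(C)C)=C\[C@H]3OC(=O)C(CO)=C3 | intermediate
19 | methanesulfonate of 18 | O=CC[C@]1(C)OC(C)(C)OC1C#C/C(CO[Si](c2ccccc2)(c2ccccc2)C(C)(C)C)=C\[C@H]3OC(=O)C(COS(C)(=O)=O)=C3 | intermediate
20 | enyne aldehyde with (2R)-4-(bromomethyl)butenolide | O=CC[C@]1(C)OC(C)(C)OC1C#C/C(CO[Si](c2ccccc2)(c2ccccc2)C(C)(C)C)=C\[C@H]3OC(=O)C(CBr)=C3 | intermediate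
21 | allylchromium dichloride from 20 | O=CC[C@]1(C)OC(C)(C)OC1C#C/C(CO[Si](c2ccccc2)(c2ccccc2)C(C)(C)C)=C\[C@H]3OC(=O)C(C[Cr](Cl)Cl)=C3 | intermediate
22 | macrocyclic alcohol (6R,7R,8S,10S), acetonide, silyl ether | O[C@H]1C[C@]2(C)OC(C)(C)OC2C#C/C(CO[Si](c3ccccc3)(c3ccccc3)C(C)(C)C)=C\[C@H]4OC(=O)C(=C)[C@@H]41 | intermediate
23 | macrocyclic methacrylate (6R,7R,8R,10S), acetonide, silyl ether | C=C(C)C(=O)O[C@@H]1C[C@]2(C)OC(C)(C)OC2C#C/C(CO[Si](c3ccccc3)(c3ccccc3)C(C)(C)C)=C\[C@H]4OC(=O)C(=C)[C@@H]41 | intermediate
24 | macrocyclic C1,C10-diol (6R,7R,8R,10S; C1 epimers) | C=C(C)C(=O)O[C@@H]1C[C@](C)(O)C(O)C#C/C(CO[Si](c2ccccc2)(c2ccccc2)C(C)(C)C)=C\[C@H]3OC(=O)C(=C)[C@@H]31 | intermediate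
25 | macrocyclic α′-hydroxy ynone (6R,7R,8R,10S) | C=C(C)C(=O)O[C@@H]1C[C@](C)(O)C(=O)C#C/C(CO[Si](c2ccccc2)(c2ccccc2)C(C)(C)C)=C\[C@H]3OC(=O)C(=C)[C@@H]31 | intermediate
26 | 15-O-tert-butyldiphenylsilyl ether of the target | C=C(C)C(=O)O[C@@H]1C[C@]2(C)OC(=CC2=O)/C(CO[Si](c3ccccc3)(c3ccccc3)C(C)(C)C)=C\[C@H]2OC(=O)C(=C)[C@@H]21 | intermediate
27 | target, (6R,7R,8R,10S) | C=C(C)C(=O)O[C@@H]1C[C@]2(C)OC(=CC2=O)/C(CO)=C\[C@H]2OC(=O)C(=C)[C@@H]21 | target

Total step count: 19. Longest linear sequence: 14 steps (steps 1–6, then 12–19); steps 7–11 form the second branch.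

Steps most likely to fail

Step 14. Ring closure to the strained ten-membered cycloalkyne may lose to intermolecular allylation, and the facial selectivity at C7 (cis- instead of trans-fused lactone) may depart from the chair model. A reversed preference at the aldehyde alone would only call for esterification with retention in step 15. The fallback sets out from 10 and 17, makes the C7–C8 bond under open-chain control and closes the ring at C3–C4 instead. Alcohol 10 is converted with CBr4/PPh3 (CH2Cl2, 0 °C) into the bromomethyl butenolide vinyl iodide F1. Zinc dust in THF/aqueous NH4Cl joins F1 and aldehyde 17 to the seco alcohol F2, where attack anti to the C6 substituent and a chair transition state should give the trans lactone and the 8S carbinol. Mitsunobu esterification with methacrylic acid gives the inverted seco methacrylate F3. Intramolecular Sonogashira coupling (Pd(PPh3)4, CuI, i-Pr2NEt, THF, high dilution) then closes the ring, and the route is rejoined at 23.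

Step 15. SN2 displacement at the hindered C8 oxyphosphonium may be outrun by elimination towards C7, whose hydrogen is allylic to the methylene lactone, or may stall. The fallback sets out from 22 and separates activation from displacement. ClCH2SO2Cl/pyridine converts 22 with retention into the C8 chloromethanesulfonate F4. Caesium methacrylate with 18-crown-6 in toluene then displaces the sulfonate with inversion under non-basic conditions, and the route is rejoined at 23.

Step 12. The amine may epimerise the butenolide γ-centre C6, trigger β-elimination of the alkoxy aldehyde, or allow copper-mediated alkyne homocoupling. The fallback sets out from 17 and uses an amine-free and copper-free coupling. Tributyltin methoxide converts the terminal alkyne of 17 into the alkynylstannane F5. Stille coupling of F5 with 10 (Pd2(dba)3, tri(2-furyl)phosphine, THF, rt) forms the C3–C4 bond, and the route is rejoined at 18.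

Further compounds
F1 | step 14 | 3-(bromomethyl)-5-[(1Z)-3-[(tert-butyldiphenylsilyl)oxy]-2-iodoprop-1-en-1-yl]furan-2(5H)-one, configuration of 10 | I/C(CO[Si](c1ccccc1)(c1ccccc1)C(C)(C)C)=C\[C@H]2OC(=O)C(CBr)=C2
F2 | step 14 | seco alcohol (8S carbinol, trans-disubstituted α-methylene lactone, vinyl iodide, terminal alkyne, acetonide) | O[C@@H](C[C@]1(C)OC(C)(C)OC1C#C)[C@H]2C(=C)C(=O)O[C@@H]2/C=C(\I)CO[Si](c3ccccc3)(c3ccccc3)C(C)(C)C
F3 | step 14 | seco methacrylate (8R ester, otherwise as F2) | C=C(C)C(=O)O[C@H](C[C@]1(C)OC(C)(C)OC1C#C)[C@H]2C(=C)C(=O)O[C@@H]2/C=C(\I)CO[Si](c3ccccc3)(c3ccccc3)C(C)(C)C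
F4 | step 15 | C8 chloromethanesulfonate of 22 (8S) | ClCS(=O)(=O)O[C@H]1C[C@]2(C)OC(C)(C)OC2C#C/C(CO[Si](c3ccccc3)(c3ccccc3)C(C)(C)C)=C\[C@H]4OC(=O)C(=C)[C@@H]41
F5 | step 12 | tributylstannyl alkyne of 17 | O=CC[C@]1(C)OC(C)(C)OC1C#C[Sn](CCCC)(CCCC)CCCC
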